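(Its constants were set for the occasion; what happens was integrated by code.)

0.0500 M of partner against 0.050 M of substrate is the number to start from, and your hunch that the partner is what counts can be tested by counting turnovers.

substrate 0.050 M; partner 0.0500 M; scavenger 0.0750 M; time 4.0 h

    substrate + partner ⇌ target + released group (K1 = 0.79, k1 = 0.58 M⁻¹ s⁻¹)
    partner + released group ⇌ idle adduct, settled at all times (K2 = 67 M⁻¹)
    scavenger + released group → scavenged by-product (k3 = 1.2 M⁻¹ s⁻¹)
    crystals ⇌ target, rate k4*(cs4 - [target]) while solid is left; crystals form when [target] > cs4 (cs4 = 37 mM, k4 = 0.93 s⁻¹)
    substrate ⇌ dormant form (K5 = 9.8, k5 = 0.026 s⁻¹)

- part of the substrate that has reacted at 4.0 h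
- share of the unused partner that is free and not bound as idle adduct, at 4.0 h

- what is said of target includes crystals
- what is said of released group includes idle adduct
- crystals is a solid; its amount is given per volume of the solution
- what has gone from substrate into another species counts as reacted, even if it can come back
- run time (flask): 4.0 h

**Turn allowance.** Each turn of step 1 takes one partner, and its released group leaves for good through one scavenger. So N = 1.00, where N, the turn allowance, is the smaller of the partner and scavenger charges over the substrate charge. The substrate and dormant form relax with a half-life of 0.403 min, far shorter than 4.0 h, so whatever part is unturned splits one to K5, and about (1 − N)/(1 + K5) of the charge stays as substrate once the allowance is spent.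

**Rate remainder.** In this flask N reaches one, so what remains at 4.0 h is a question of rate. Call p the pool of substrate plus dormant form. With partner charged equal to substrate, partner left, free and bound, equals p, and substrate is p/(1 + K5). The substrate charge exceeds the solubility cs4 of target, so I hold dissolved target at cs4 and scavenger near its own charge less the substrate charge. A released group then escapes return with share f = 52.5%. Taking f over the whole run, 1/p grows linearly at k1·f/(1 + K5), which gives p = 2.35 mM and, for c, the part of the substrate reacted, 99.6%. Balancing the forward rate of step 1 against return and scavenging puts free released group at 5.18 × 10⁻⁶ M, so idle adduct over free partner is K2 times that, 0.0347%, and fr, the free share of the unused partner, is >99.9%.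

**The result.** The forecast gives 99.6% for c and >99.9% for fr, “with target held at its 37 mM solubility”. The simulation gives 99.6% for c and >99.9% for fr.

**Fast split.** The relaxation half-life of 0.403 min stands against a run of 4.0 h, and at 4.00 h this flask holds 0.405% of its charge as substrate beside 4.07% as dormant form, a ratio of 10.0 against K5 = 9.8. In the flask with 0.020 M of partner, where partner is the limiting reagent with 0% of it left, N is 0.400, the split of the unturned part gives 5.56% as substrate, and that flask holds 5.6% at 4.00 h.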